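**Retrosynthetic overview**

1. Aristophenone A (PPAP numbering: C1/C5 bridgeheads; ring A = C1–C2–C3–C4–C5–C9; ring B = C1–C8–C7–C6–C5–C9; C8 = CMe2; C9 = bridging ketone) is traced back to the 7-vinyl bicyclic trione 13 by late C3 aroylation and conversion of the C7 vinyl group into prenyl.
2. Trione 13 comes from the acyclic carbinol diester 10 in one anionic domino: an oxy-Cope shift makes C7–C8, the enolate so formed closes ring B by a Dieckmann reaction (C1–C9), and the acetyl enolate then closes ring A (C3–C4) in the same flask.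
3. Enabling feature: in ring B, C1 is the carbon between the C2 and C9 carbonyls and its neighbour C8 is the quaternary carbon bonded to C7. Read backwards, C8=C1–C2(O⁻)–CH2–CH=C7 is a hexa-1,5-dien-3-olate, and C9 is one ester of a prochiral malonate carbon (C5).
4. Stereocontrol: one carbinol stereocentre (C2 of 7, set by catalytic allylboration) is relayed to C7 through the chair [3,3] transition state; C7 then fixes C1 and C5 because only the 7-exo bicycle can close.
5. Fragments: enone 5 (from acetylacetone) gives carbinol 7, which is joined to malonate 9 by cross-metathesis; ring order is B, then A.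

Key step: step 7

Remark: PPAP numbering is used for the bicyclic compounds (C1 is the bridgehead next to C8(Me)2); enolised di- and triketones are drawn as one tautomer and their tautomers are treated as the same compound, CIP descriptors referring to the tautomer drawn.

**Route**

Step 1
Reactants: 1 pentane-2,4-dione; 2 1-bromo-3-methylbut-2-ene
Product: 3 3-(3-methylbut-2-en-1-yl)pentane-2,4-dione
Conditions: K2CO3, acetone, reflux
Reagents that add atoms: none
Why: SN2 C-alkylation of the stabilised β-diketone enolate by the allylic bromide; no stereocentre is formed.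

Step 2
Reactants: 3 3-(3-methylbut-2-en-1-yl)pentane-2,4-dione
Product: 4 3-(3-methylbut-2-en-1-yl)-4-oxopent-2-en-2-yl trifluoromethanesulfonate (E/Z mixture)
Conditions: NaH, Et2O, 0 °C; then Tf2O, −78 → 0 °C
Reagents that add atoms: trifluoromethanesulfonic anhydride, O=S(=O)(OS(=O)(=O)C(F)(F)F)C(F)(F)F
Why: O-sulfonylation of the sodium enolate (enol triflate formation); the alkene geometry is irrelevant because both β-substituents end as methyl.

Step 3
Reactants: 4 3-(3-methylbut-2-en-1-yl)-4-oxopent-2-en-2-yl trifluoromethanesulfonate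
Product: 5 6-methyl-3-(propan-2-ylidene)hept-5-en-2-one
Conditions: Me2CuLi, Et2O, −78 → −20 °C
Reagents that add atoms: lithium dimethylcuprate, [Li+].C[Cu-]C
Why: cuprate addition–elimination at the β-carbon of the β-triflyloxy enone (vinyl triflate–cuprate coupling) should install the second methyl and give the tetrasubstituted enone.

Step 4
Reactants: 5 6-methyl-3-(propan-2-ylidene)hept-5-en-2-one; 6 2-allyl-4,4,5,5-tetramethyl-1,3,2-dioxaborolane
Product: 7 (4R)-4,8-dimethyl-5-(propan-2-ylidene)nona-1,7-dien-4-ol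
Conditions: CuF(PPh3)3·2EtOH (cat.), i-Pr-DuPHOS (cat., antipode giving the R alcohol), La(Oi-Pr)3 (cat.), DMF, −40 °C; aq. NH4Cl
Reagents that add atoms: none
Why: copper-catalysed enantioselective allylboration of a methyl ketone (1,2-addition; 1,4-addition is blocked at the fully substituted β-carbon) should set the only catalyst-controlled stereocentre, the carbinol carbon, as R by discrimination between methyl and the twisted tetrasubstituted alkenyl group.

Step 5
Reactants: 8 dimethyl 2-(prop-2-en-1-yl)propanedioate; 2 1-bromo-3-methylbut-2-ene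
Product: 9 dimethyl 2-(3-methylbut-2-en-1-yl)-2-(prop-2-en-1-yl)propanedioate
Conditions: NaH, THF, 0 °C → rt
Reagents that add atoms: none
Why: malonate enolate alkylation (SN2) with the allylic bromide gives the prochiral quaternary carbon that becomes C5.

Step 6
Reactants: 7 (4R)-4,8-dimethyl-5-(propan-2-ylidene)nona-1,7-dien-4-ol; 9 dimethyl 2-(3-methylbut-2-en-1-yl)-2-(prop-2-en-1-yl)propanedioate (excess)
Product: 10 dimethyl 2-[(2E,5R)-5-hydroxy-5,9-dimethyl-6-(propan-2-ylidene)deca-2,8-dien-1-yl]-2-(3-methylbut-2-en-1-yl)propanedioate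
Conditions: second-generation Grubbs catalyst (5 mol %), CH2Cl2, 40 °C
Reagents that add atoms: none
Why: olefin cross-metathesis of the two monosubstituted alkenes (tri- and tetrasubstituted alkenes are spectators) should be E-selective because both allylic positions are heavily branched, and any Z isomer is removed on AgNO3–silica since it would relay to the enantiomeric series.

Step 7
Reactants: 10 dimethyl 2-[(2E,5R)-5-hydroxy-5,9-dimethyl-6-(propan-2-ylidene)deca-2,8-dien-1-yl]-2-(3-methylbut-2-en-1-yl)propanedioate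
Product: 13 (1R,5S,7S)-7-ethenyl-8,8-dimethyl-1,5-bis(3-methylbut-2-en-1-yl)bicyclo[3.3.1]nonane-2,4,9-trione, via acyclic potassium enolate 11 (not isolated), via monocyclic diketo ester 12 (not isolated)
Conditions: KH (3 equiv), 18-crown-6, THF, 0 → 50 °C; then 1 M HCl
Reagents that add atoms: none
Why: KH/18-crown-6 gives the free tertiary alkoxide of the hexa-1,5-dien-3-ol unit C8=C1–C2(O⁻)–CH2–CH=C7, whose anion-accelerated oxy-Cope [3,3] shift forms the hindered C7–C8 bond and unveils the C1=C2 enolate 11; this enolate acylates one malonate ester (Dieckmann, 6-(enolexo)-exo-trig, ring B, bond C1–C9) to give 12, and the acetyl enolate then closes ring A on the second ester (Claisen, 6-(enolendo)-exo-trig, bond C3–C4) to the stable β-diketonate. The closest known reaction type is the tandem alkoxide-accelerated oxy-Cope rearrangement/Dieckmann cyclisation used to build bridged bicyclic ketones. C7 is set by chirality transfer from the R carbinol through a chair transition state in which the E alkene places C6 equatorial and the axial methyl of the C8 terminus forces the C2 methyl equatorial (oxide axial). C1 and C5 are set by the bicycle itself, because the Dieckmann step is reversible under the methoxide released and only the isomer with acetyl and ester cis-diaxial and anti to the equatorial C7 vinyl group can close ring A on a chair ring B (7-exo), the 7-endo alternative needing a boat. The step needs the sigmatropic shift to outrun retro-allylation of the alkoxide and C-acylation at C1 instead of at the methyl carbon; the crown ether and low starting temperature serve the first, and ring size (six against eight) secures the second.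

Step 8
Reactants: 13 (1R,5S,7S)-7-ethenyl-8,8-dimethyl-1,5-bis(3-methylbut-2-en-1-yl)bicyclo[3.3.1]nonane-2,4,9-trione
Product: 15 (1R,5S,7R)-8,8-dimethyl-7-(3-methylbut-3-en-1-yl)-1,5-bis(3-methylbut-2-en-1-yl)bicyclo[3.3.1]nonane-2,4,9-trione, via alkylborane 14 (not isolated)
Conditions: 9-BBN (2.2 equiv), THF, 0 °C → rt; then 2-bromopropene, Pd(dppf)Cl2 (cat.), K3PO4, DMF/H2O, 50 °C
Reagents that add atoms: 2-bromopropene, CC(Br)=C
Why: anti-Markovnikov hydroboration of the only monosubstituted alkene (a further equivalent of 9-BBN is taken up by the enolised dione and released on work-up) followed by B-alkyl Suzuki–Miyaura coupling should give the 3-methylbut-3-enyl chain without touching a stereocentre.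

Step 9
Reactants: 15 (1R,5S,7R)-8,8-dimethyl-7-(3-methylbut-3-en-1-yl)-1,5-bis(3-methylbut-2-en-1-yl)bicyclo[3.3.1]nonane-2,4,9-trione
Product: 16 (1R,5S,7R)-8,8-dimethyl-1,5,7-tris(3-methylbut-2-en-1-yl)bicyclo[3.3.1]nonane-2,4,9-trione
Conditions: Co(salen)Cl (salen = N,N′-bis(3,5-di-tert-butylsalicylidene)-1,2-cyclohexanediaminate) (cat.), PhSiH3 (cat.), benzene, rt
Reagents that add atoms: none
Why: cobalt-hydride hydrogen-atom-transfer isomerisation should move the 1,1-disubstituted double bond by one position into the trisubstituted prenyl position, the thermodynamic sink in which the other two side chains already sit.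

Step 10
Reactants: 16 (1R,5S,7R)-8,8-dimethyl-1,5,7-tris(3-methylbut-2-en-1-yl)bicyclo[3.3.1]nonane-2,4,9-trione; 17 3,4-diacetoxybenzoic acid
Product: 19 3,4-di-O-acetylaristophenone A, via enol ester 18 (not isolated)
Conditions: DCC, DMAP, CH2Cl2, 0 °C → rt
Reagents that add atoms: none
Why: Steglich O-acylation of the enolised 1,3-dione followed by DMAP-mediated O-to-C acyl transfer (the standard route to 2-acylcyclohexane-1,3-diones) should place the aroyl group on C3, the only carbon between the two ring A carbonyls.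

Step 11
Reactants: 19 3,4-di-O-acetylaristophenone A
Product: 20 aristophenone A
Conditions: K2CO3, MeOH (degassed), 0 °C → rt; then 1 M HCl
Reagents that add atoms: none
Why: base-mediated methanolysis (transesterification) of the two aryl acetates should free the catechol without touching the vinylogous acid or the prenyl groups.

**Compound list**

1 | pentane-2,4-dione | CC(=O)CC(C)=O | starting material
2 | 1-bromo-3-methylbut-2-ene | CC(C)=CCBr | starting material
3 | 3-(3-methylbut-2-en-1-yl)pentane-2,4-dione | CC(=O)C(CC=C(C)C)C(C)=O | intermediate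
4 | 3-(3-methylbut-2-en-1-yl)-4-oxopent-2-en-2-yl trifluoromethanesulfonate (E/Z mixture) | CC(=O)C(CC=C(C)C)=C(C)OS(=O)(=O)C(F)(F)F | intermediate
5 | 6-methyl-3-(propan-2-ylidene)hept-5-en-2-one | CC(=O)C(CC=C(C)C)=C(C)C | intermediate
6 | 2-allyl-4,4,5,5-tetramethyl-1,3,2-dioxaborolane | C=CCB1OC(C)(C)C(C)(C)O1 | starting material
7 | (4R)-4,8-dimethyl-5-(propan-2-ylidene)nona-1,7-dien-4-ol | C=CC[C@@](C)(O)C(CC=C(C)C)=C(C)C | intermediate
8 | dimethyl 2-(prop-2-en-1-yl)propanedioate | C=CCC(C(=O)OC)C(=O)OC | starting material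
9 | dimethyl 2-(3-methylbut-2-en-1-yl)-2-(prop-2-en-1-yl)propanedioate | C=CCC(CC=C(C)C)(C(=O)OC)C(=O)OC | intermediate
10 | dimethyl 2-[(2E,5R)-5-hydroxy-5,9-dimethyl-6-(propan-2-ylidene)deca-2,8-dien-1-yl]-2-(3-methylbut-2-en-1-yl)propanedioate | COC(=O)C(CC=C(C)C)(C/C=C/C[C@@](C)(O)C(CC=C(C)C)=C(C)C)C(=O)OC | intermediate
11 | potassium enolate: dimethyl 2-[(2S,4Z)-2-ethenyl-3,3-dimethyl-4-(3-methylbut-2-en-1-yl)-5-oxidohex-4-en-1-yl]-2-(3-methylbut-2-en-1-yl)propanedioate, potassium salt | C=C[C@H](CC(CC=C(C)C)(C(=O)OC)C(=O)OC)C(C)(C)/C(CC=C(C)C)=C(\[O-])C.[K+] | intermediate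
12 | methyl (1R,3R,5S)-3-acetyl-5-ethenyl-4,4-dimethyl-1,3-bis(3-methylbut-2-en-1-yl)-2-oxocyclohexane-1-carboxylate (acetyl and ester cis, both trans to vinyl) | C=C[C@@H]1C[C@](C(=O)OC)(CC=C(C)C)C(=O)[C@@](CC=C(C)C)(C(C)=O)C1(C)C | intermediate
13 | (1R,5S,7S)-7-ethenyl-8,8-dimethyl-1,5-bis(3-methylbut-2-en-1-yl)bicyclo[3.3.1]nonane-2,4,9-trione (vinyl exo) | C=C[C@@H]1C[C@]2(CC=C(C)C)C(=O)[C@@](CC=C(C)C)(C(=O)CC2=O)C1(C)C | intermediate
14 | 9-{2-[(1R,5S,7R)-8,8-dimethyl-1,5-bis(3-methylbut-2-en-1-yl)-2,4,9-trioxobicyclo[3.3.1]nonan-7-yl]ethyl}-9-borabicyclo[3.3.1]nonane | C1CC2CCCC(C1)B2CC[C@@H]3C[C@]4(CC=C(C)C)C(=O)[C@@](CC=C(C)C)(C(=O)CC4=O)C3(C)C | intermediate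
15 | (1R,5S,7R)-8,8-dimethyl-7-(3-methylbut-3-en-1-yl)-1,5-bis(3-methylbut-2-en-1-yl)bicyclo[3.3.1]nonane-2,4,9-trione | C=C(C)CC[C@@H]1C[C@]2(CC=C(C)C)C(=O)[C@@](CC=C(C)C)(C(=O)CC2=O)C1(C)C | intermediate
16 | (1R,5S,7R)-8,8-dimethyl-1,5,7-tris(3-methylbut-2-en-1-yl)bicyclo[3.3.1]nonane-2,4,9-trione | CC(C)=CC[C@@H]1C[C@]2(CC=C(C)C)C(=O)[C@@](CC=C(C)C)(C(=O)CC2=O)C1(C)C | intermediate
17 | 3,4-diacetoxybenzoic acid | CC(=O)Oc1ccc(cc1OC(C)=O)C(=O)O | starting material
18 | enol 3,4-diacetoxybenzoate of 16 (O-acyl on the C4 oxygen, C2 ketone; 1R,5S,7R) | CC(C)=CC[C@@H]1C[C@]2(CC=C(C)C)C(=O)[C@@](CC=C(C)C)(C(=O)C=C2OC(=O)c3ccc(OC(C)=O)c(OC(C)=O)c3)C1(C)C | intermediate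
19 | 3,4-di-O-acetylaristophenone A: (1S,5S,7R)-3-(3,4-diacetoxybenzoyl)-4-hydroxy-8,8-dimethyl-1,5,7-tris(3-methylbut-2-en-1-yl)bicyclo[3.3.1]non-3-ene-2,9-dione | CC(C)=CC[C@@H]1C[C@]2(CC=C(C)C)C(=O)[C@@](CC=C(C)C)(C(=O)C(C(=O)c3ccc(OC(C)=O)c(OC(C)=O)c3)=C2O)C1(C)C | intermediate
20 | aristophenone A: (1S,5S,7R)-3-(3,4-dihydroxybenzoyl)-4-hydroxy-8,8-dimethyl-1,5,7-tris(3-methylbut-2-en-1-yl)bicyclo[3.3.1]non-3-ene-2,9-dione | CC(C)=CC[C@@H]1C[C@]2(CC=C(C)C)C(=O)[C@@](CC=C(C)C)(C(=O)C(C(=O)c3ccc(O)c(O)c3)=C2O)C1(C)C | target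

**Step count and risks**

Total steps: 11. Longest linear sequence: 10 (steps 1–4, then 6–11).

Steps most likely to fail:

Step 7. The hindered potassium alkoxide may fragment by loss of the allylic carbanion (retro-allylation) before the sigmatropic shift, or the first Dieckmann adduct may fail to equilibrate to the productive cis arrangement. The fallback sets out from 10 and separates the pericyclic event from the condensations: silylation (TMSOTf, 2,6-lutidine, CH2Cl2) gives the trimethylsilyl ether F1, which has no alkoxide to fragment. Its neutral siloxy-Cope rearrangement (o-dichlorobenzene, 200 °C) should give the silyl enol ether F2 through the same chair. MeLi (THF, 0 °C) then unmasks the lithium enolate, and warming with KOt-Bu (cat.) at 50 °C followed by 1 M HCl lets the two condensations equilibrate; the sequence comes back to the route at 13.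

Step 4. Addition to a ketone flanked by a twisted tetrasubstituted alkene may be slow and show poor facial discrimination. The fallback sets out from 5 and replaces catalyst control by stoichiometric reagent control: the allyl group is delivered through a closed six-membered transition state from enantiopure B-allyl-10-phenyl-9-borabicyclo[3.3.2]decane (Et2O, −78 °C, oxidative work-up), a reagent class made for methyl ketones. No new isolated compound arises (F0), and the sequence comes back at 7.

Step 9. The hydrogen-atom-transfer catalyst may also engage the existing trisubstituted alkenes or the enol, leading to reduction or radical cyclisation instead of a clean one-position shift. The fallback sets out from 13 (bypassing 15) and builds the prenyl group by olefination: 9-BBN followed by buffered H2O2 (NaOAc) gives the primary alcohol F3; oxidation with (n-Pr4N)RuO4 (cat.) and NMO gives the aldehyde F4; Wittig reaction with excess isopropylidenetriphenylphosphorane, the dione being carried as its enolate, should give the prenyl group, and the sequence comes back at 16.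

Further compounds
F1 | step 7 | dimethyl 2-[(2E,5R)-5,9-dimethyl-6-(propan-2-ylidene)-5-(trimethylsilyloxy)deca-2,8-dien-1-yl]-2-(3-methylbut-2-en-1-yl)propanedioate | COC(=O)C(CC=C(C)C)(C/C=C/C[C@@](C)(O[Si](C)(C)C)C(CC=C(C)C)=C(C)C)C(=O)OC
F2 | step 7 | dimethyl 2-[(2S,4Z)-2-ethenyl-3,3-dimethyl-4-(3-methylbut-2-en-1-yl)-5-(trimethylsilyloxy)hex-4-en-1-yl]-2-(3-methylbut-2-en-1-yl)propanedioate | C=C[C@H](CC(CC=C(C)C)(C(=O)OC)C(=O)OC)C(C)(C)/C(CC=C(C)C)=C(\O[Si](C)(C)C)C
F0 | step 4 | none | none
F3 | step 9 | (1R,5S,7S)-7-(2-hydroxyethyl)-8,8-dimethyl-1,5-bis(3-methylbut-2-en-1-yl)bicyclo[3.3.1]nonane-2,4,9-trione | OCC[C@@H]1C[C@]2(CC=C(C)C)C(=O)[C@@](CC=C(C)C)(C(=O)CC2=O)C1(C)C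
F4 | step 9 | 2-[(1R,5S,7S)-8,8-dimethyl-1,5-bis(3-methylbut-2-en-1-yl)-2,4,9-trioxobicyclo[3.3.1]nonan-7-yl]acetaldehyde | O=CC[C@@H]1C[C@]2(CC=C(C)C)C(=O)[C@@](CC=C(C)C)(C(=O)CC2=O)C1(C)C
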